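**Retrosynthetic overview**
1. Target ⇒ bis-desprenyl spiro trione 12 by a final gem-diprenylation at the one free ring carbon.
2. Ring C (the acyl-trione) is built de novo on the spiro carbon rather than by dearomatising an acylphloroglucinol: Dieckmann closure of triketo ester 11, itself from a β-diketone dianion opening the bridged lactone 8.
3. Key step: oxidative radical 6-endo cyclisation/lactonisation of malonate 7 with Mn(OAc)3 closes ring B, sets the axial C4–O bond and makes the two malonate carbonyls different, which fixes the spiro centre.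
4. Malonate 7 ⇐ ring A cyclopentane from (R)-limonene oxide by periodate cleavage and a 5-enolexo aldol, then iodide and malonate alkylation.
5. Ring order: A (aldol) → B plus lactone bridge (radical) → C (Claisen/Dieckmann).

Assumption: 1 is bought as the commercial cis/trans mixture; names use hydrindane locants (C1 ring A carbinol, C3a/C7a fusion, C4 ring B carbinol, C6 spiro) and primed locants for ring C (C1' spiro, C2' C=O next to acyl-bearing C3', C5' next to C6' C=O).

**Step 1**
Reactants: 1 (4R)-limonene 1,2-oxide (cis/trans mixture)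
Product: 2 (3R)-6-oxo-3-(prop-1-en-2-yl)heptanal
Conditions: H5IO6 (1.1 equiv), THF/H2O, 0 °C to rt
Reagents that add atoms: water, O
Why: One-pot epoxide hydrolysis and periodate glycol cleavage (Malaprade type) converges both epoxide isomers, leaves the 1,1-disubstituted alkene alone and does not touch the limonene C4 stereocentre.

**Step 2**
Reactants: 2 (3R)-6-oxo-3-(prop-1-en-2-yl)heptanal
Product: 4 (1R,2R,3R)-2-(hydroxymethyl)-1-methyl-3-(prop-1-en-2-yl)cyclopentan-1-ol, via hydroxy aldehyde 3 (not isolated)
Conditions: L-proline (20 mol%), DMSO, rt; then MeOH, NaBH4, 0 °C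
Reagents that add atoms: none
Why: Proline-catalysed 5-enolexo intramolecular aldol addition (aldehyde enamine onto the methyl ketone) puts CHO trans to the resident isopropenyl group (catalyst face matched with substrate bias) and, through the compact hydrogen-bonded five-ring transition state, OH cis to CHO, so both new centres are set; NaBH4 traps the β-hydroxy aldehyde before E1cB dehydration.

**Step 3**
Reactants: 4 (1R,2R,3R)-2-(hydroxymethyl)-1-methyl-3-(prop-1-en-2-yl)cyclopentan-1-ol
Product: 5 (1R,2S,3R)-2-(iodomethyl)-1-methyl-3-(prop-1-en-2-yl)cyclopentan-1-ol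
Conditions: PPh3, I2, imidazole, CH2Cl2, 0 °C to rt
Reagents that add atoms: iodine, [I][I]
Why: Appel-type iodination is selective for the primary alcohol over the tertiary one and touches no stereocentre.

**Step 4**
Reactants: 5 (1R,2S,3R)-2-(iodomethyl)-1-methyl-3-(prop-1-en-2-yl)cyclopentan-1-ol; 6 dimethyl malonate
Product: 7 dimethyl 2-{[(1S,2R,5R)-2-hydroxy-2-methyl-5-(prop-1-en-2-yl)cyclopentyl]methyl}propanedioate
Conditions: 6 (3 equiv), Cs2CO3 (1.5 equiv), DMF, 60 °C
Reagents that add atoms: none
Why: SN2 malonate alkylation of a β-branched primary iodide; the carbonate base is too weak to form the tertiary alkoxide, so oxetane closure and Grob fragmentation are suppressed.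

**Step 5**
Reactants: 7 dimethyl 2-{[(1S,2R,5R)-2-hydroxy-2-methyl-5-(prop-1-en-2-yl)cyclopentyl]methyl}propanedioate
Product: 8 methyl (1R,3aR,4S,6S,7aS)-1-hydroxy-1,4-dimethyloctahydro-1H-indene-6-carboxylate 6,4-carbolactone (trans-fused; axial C6 carbonyl bridged to the C4 oxygen)
Conditions: Mn(OAc)3 (2.2 equiv), AcOH (0.05 M, degassed), 70 °C
Reagents that add atoms: none
Why: Mn(OAc)3-mediated oxidative free-radical cyclisation: the malonyl radical closes 6-endo onto the isopropenyl CH2 (5-exo would give a trans-fused bicyclo[3.3.0]octane), trivalent manganese oxidises the tertiary radical to the cation, and only the axial ester can reach it, so lactonisation with loss of the O-methyl group sets C4–O axial (4S) and differentiates the two carbonyls on C6 (6S).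

**Step 6**
Reactants: 8 methyl (1R,3aR,4S,6S,7aS)-1-hydroxy-1,4-dimethyloctahydro-1H-indene-6-carboxylate 6,4-carbolactone; 9 5-methylhexane-2,4-dione
Product: 11 methyl (1R,3aR,4S,6R,7aS)-1,4-dihydroxy-1,4-dimethyl-6-(6-methyl-3,5-dioxoheptanoyl)octahydro-1H-indene-6-carboxylate, via dilithium dianion 10 (not isolated)
Conditions: 9 (3 equiv), LiN(iPr)2 (6 equiv), THF, 0 °C; then 8, −78 to 0 °C; aq. HCl
Reagents that add atoms: none
Why: Claisen-type acylation of a β-diketone dianion at its terminal carbon: the strained bridged γ-lactone is a faster acceptor than the neopentyl methyl ester, so the chain goes onto the axial carbonyl (future C6'), the C4 alkoxide is released and no stereocentre is touched.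

**Step 7**
Reactants: 11 methyl (1R,3aR,4S,6R,7aS)-1,4-dihydroxy-1,4-dimethyl-6-(6-methyl-3,5-dioxoheptanoyl)octahydro-1H-indene-6-carboxylate
Product: 12 (1R,3aR,4S,6R,7aS)-1,4-dihydroxy-1,4-dimethyl-3'-(2-methylpropanoyl)spiro[octahydroindene-6,1'-cyclohexane]-2',4',6'-trione (4'-enol)
Conditions: NaOMe (3 equiv), MeOH, 65 °C; then aq. HCl
Reagents that add atoms: none
Why: Dieckmann (intramolecular Claisen) condensation: the CH2 between the central carbonyl and the isobutyryl group attacks the equatorial ester and closes ring C as its stabilised triketone enolate, so the acyl-bearing carbon ends up next to C2' and the lactone-defined differentiation becomes the spiro configuration (6R).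

**Step 8**
Reactants: 12 (1R,3aR,4S,6R,7aS)-1,4-dihydroxy-1,4-dimethyl-3'-(2-methylpropanoyl)spiro[octahydroindene-6,1'-cyclohexane]-2',4',6'-trione; 13 1-bromo-3-methylbut-2-ene (prenyl bromide)
Product: 15 target, via monoprenyl trione 14 (not isolated)
Conditions: NaOMe (2.5 equiv), MeOH, 0 °C; 13 (2.5 equiv), 0 °C to rt
Reagents that add atoms: none
Why: Twofold C-alkylation of the vinylogous-acid enolate at C5', the only ring C carbon still bearing hydrogen (acyl-bearing C3' is blocked); the tertiary alcohols are not alkylated at this basicity and no stereocentre is affected.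

**Compound list**
1 | (4R)-limonene 1,2-oxide, (4R)-1-methyl-4-(prop-1-en-2-yl)-7-oxabicyclo[4.1.0]heptane, cis/trans mixture | CC(=C)[C@@H]1CCC2(C)OC2C1 | starting material
2 | (3R)-6-oxo-3-(prop-1-en-2-yl)heptanal | C=C(C)[C@@H](CC=O)CCC(C)=O | intermediate
3 | (1S,2R,5R)-2-hydroxy-2-methyl-5-(prop-1-en-2-yl)cyclopentane-1-carbaldehyde (OH cis to CHO, CHO trans to isopropenyl) | O=C[C@H]1[C@@H](CC[C@@]1(C)O)C(C)=C | intermediate
4 | (1R,2R,3R)-2-(hydroxymethyl)-1-methyl-3-(prop-1-en-2-yl)cyclopentan-1-ol | OC[C@H]1[C@@H](CC[C@@]1(C)O)C(C)=C | intermediate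
5 | (1R,2S,3R)-2-(iodomethyl)-1-methyl-3-(prop-1-en-2-yl)cyclopentan-1-ol | IC[C@H]1[C@@H](CC[C@@]1(C)O)C(C)=C | intermediate
6 | dimethyl malonate | COC(=O)CC(=O)OC | starting material
7 | dimethyl 2-{[(1S,2R,5R)-2-hydroxy-2-methyl-5-(prop-1-en-2-yl)cyclopentyl]methyl}propanedioate | COC(=O)C(C[C@H]1[C@@H](CC[C@@]1(C)O)C(C)=C)C(=O)OC | intermediate
8 | methyl (1R,3aR,4S,6S,7aS)-1-hydroxy-1,4-dimethyloctahydro-1H-indene-6-carboxylate 6,4-carbolactone (trans-hydrindane; 6-oxabicyclo[3.2.1]octan-7-one bridge; equatorial CO2Me) | O=C1O[C@@]2(C)C[C@]1(C(=O)OC)C[C@H]3[C@H]2CC[C@@]3(C)O | intermediate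
9 | 5-methylhexane-2,4-dione | CC(=O)CC(=O)C(C)C | starting material
10 | dilithium 1,3-dianion of 5-methylhexane-2,4-dione | C=C([O-])C=C([O-])C(C)C.[Li+].[Li+] | intermediate
11 | methyl (1R,3aR,4S,6R,7aS)-1,4-dihydroxy-1,4-dimethyl-6-(6-methyl-3,5-dioxoheptanoyl)octahydro-1H-indene-6-carboxylate (drawn as triketo form; enol and lactol tautomers expected) | COC(=O)[C@]1(C(=O)CC(=O)CC(=O)C(C)C)C[C@H]2[C@@H](CC[C@@]2(C)O)[C@@](C)(O)C1 | intermediate
12 | (1R,3aR,4S,6R,7aS)-1,4-dihydroxy-1,4-dimethyl-3'-(2-methylpropanoyl)spiro[octahydroindene-6,1'-cyclohexane]-2',4',6'-trione, 4'-enol (C6' carbonyl axial, syn to the C4 hydroxyl) | O=C(C(C)C)C1=C(O)CC(=O)[C@]2(C[C@H]3[C@@H](CC[C@@]3(C)O)[C@@](C)(O)C2)C1=O | intermediate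
13 | 1-bromo-3-methylbut-2-ene (prenyl bromide) | CC(C)=CCBr | starting material
14 | 5'-mono(3-methylbut-2-enyl) analogue of 12 (dienol tautomer drawn) | CC(C)=CCC1=C(O)[C@]2(C[C@H]3[C@@H](CC[C@@]3(C)O)[C@@](C)(O)C2)C(=O)C(C(=O)C(C)C)=C1O | intermediate
15 | (1R,3aR,4S,6R,7aS)-1,4-dihydroxy-1,4-dimethyl-5',5'-bis(3-methylbut-2-enyl)-3'-(2-methylpropanoyl)spiro[octahydroindene-6,1'-cyclohexane]-2',4',6'-trione, 4'-enol | CC(C)=CCC1(CC=C(C)C)C(=O)[C@]2(C[C@H]3[C@@H](CC[C@@]3(C)O)[C@@](C)(O)C2)C(=O)C(C(=O)C(C)C)=C1O | target

**Totals**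
Total steps: 8. Longest linear sequence: 8 steps (1 to 15).

**Three steps most likely to fail**

Step 5 (the cation may eliminate or take up acetate instead of lactonising). The fallback sets out from 7 and comes back at 8. The isopropenyl group of 7 is epoxidised with mCPBA (CH2Cl2, NaHCO3, 0 °C) to dimethyl 2-{[(1S,2R,5R)-2-hydroxy-2-methyl-5-(2-methyloxiran-2-yl)cyclopentyl]methyl}propanedioate F3, obtained as roughly a 1:1 mixture at the new carbinol carbon. Catalytic NaOMe in MeOH at 50 °C then lets the malonate anion open the epoxide at its CH2 terminus (6-endo-tet; the exo mode would need attack at a fully substituted carbon). The epimer whose alkoxide is axial lactonises onto the axial ester to give 8, and the other epimer stays as a hydroxy diester and is separated. This replaces the radical–polar crossover by a purely ionic closure at the price of at most half the material.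

Step 6 (the dianion may attack the methyl ester in competition with the lactone, which would lead to the spiro epimer). The fallback sets out from 8 and comes back at 12, with the ring C bonds made in the opposite order so that connectivity cannot be ambiguous. Saponification (LiOH, THF/H2O, 50 °C) and acidification, which re-closes the only possible lactone, give (1R,3aR,4S,6S,7aS)-1-hydroxy-1,4-dimethyloctahydro-1H-indene-6-carboxylic acid 6,4-carbolactone F4. Carbonyldiimidazole in THF converts its free equatorial carboxyl into the acyl imidazolide F5, which has no α-hydrogen and cannot form a ketene. The magnesium enolate of 9 (MgCl2, Et3N, MeCN) is C-acylated by it to give the 2-acyl-1,3-diketone lactone F6, in which the equatorial carbonyl is already bonded to the acyl-bearing carbon. LiN(iPr)2 (3.5 equiv, THF, −78 to 0 °C) then deprotonates the acetyl methyl group, which attacks the lactone carbonyl intramolecularly (6-exo Claisen), releases the C4 alkoxide and gives 12 after acidic work-up.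

Step 2 (the aldol may dehydrate or give the wrong carbinol epimer). The fallback sets out from 2 and comes back at 4 through 3. Classical condensation of 2 (piperidine, AcOH, benzene, reflux) gives the conjugated enal (S)-2-methyl-5-(prop-1-en-2-yl)cyclopent-1-ene-1-carbaldehyde F1. Nucleophilic epoxidation (H2O2, NaOH, MeOH, 0 °C) occurs anti to the isopropenyl group and gives 5-methyl-2-(prop-1-en-2-yl)-6-oxabicyclo[3.1.0]hexane-1-carbaldehyde F2, which fixes the carbinol configuration by substrate control. Reductive cleavage of the α-C–O bond with SmI2 (THF/MeOH, −90 °C), in which divalent samarium generates the enolate that is protonated to the more stable all-trans aldehyde, returns 3. Compound 3 is reduced in the same flask with NaBH4 as in step 2 to rejoin the route at 4.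

**Further compounds**
F1 | step 2 | (S)-2-methyl-5-(prop-1-en-2-yl)cyclopent-1-ene-1-carbaldehyde | CC1=C(C=O)[C@@H](CC1)C(C)=C
F2 | step 2 | 5-methyl-2-(prop-1-en-2-yl)-6-oxabicyclo[3.1.0]hexane-1-carbaldehyde, epoxide oxygen anti to isopropenyl | O=C[C@@]12O[C@]1(C)CC[C@H]2C(C)=C
F3 | step 5 | dimethyl 2-{[(1S,2R,5R)-2-hydroxy-2-methyl-5-(2-methyloxiran-2-yl)cyclopentyl]methyl}propanedioate, both oxirane epimers | COC(=O)C(C[C@H]1[C@@H](CC[C@@]1(C)O)C1(C)CO1)C(=O)OC
F4 | step 6 | (1R,3aR,4S,6S,7aS)-1-hydroxy-1,4-dimethyloctahydro-1H-indene-6-carboxylic acid 6,4-carbolactone | O=C1O[C@@]2(C)C[C@]1(C(=O)O)C[C@H]3[C@H]2CC[C@@]3(C)O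
F5 | step 6 | acyl imidazolide of F4 | O=C1O[C@@]2(C)C[C@]1(C(=O)n4ccnc4)C[C@H]3[C@H]2CC[C@@]3(C)O
F6 | step 6 | lactone of F4 carrying a 2-acetyl-4-methyl-3-oxopentanoyl group on C6 | O=C1O[C@@]2(C)C[C@]1(C(=O)C(C(C)=O)C(=O)C(C)C)C[C@H]3[C@H]2CC[C@@]3(C)O
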